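The biflavanone is opened at O1–C8a in both C rings and cut at C4–C4a and C4''–C4a''. This leaves the acyclic chain C2–C3–C3''–C2'', a twofold-symmetric stereotetrad with a 4-methoxyphenyl carbinol at each end. That chain is the feature exploited, because each carbinol–allyl pair is what a [2,3]-Wittig shift of an (E)-allyl benzyl ether delivers. One operation on an achiral (2E,4E)-hexadienyl bis(4-methoxybenzyl) ether forms C2–C3 and C2''–C3'', sets all four centres, and leaves two vinyl groups that become C4 and C4''. The precursor carries OCD2 groups, which shield the dienylic positions from the base and are lost on ozonolysis. Rings A and C follow by aryllithium addition and fluoride displacement. One 7-OH is methylated last.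

Key step: step 4

Remark on numbering and configuration: flavanone numbering is used for all intermediates (unprimed = 5,7-dihydroxy unit, doubly primed = 7''-methoxy unit). The target is (2S,3R,2''S,3''R) with both C rings 2,3-trans. Because the rings are closed through oxygen with retention at C2 and C2'', it maps onto the (1S,2R,3R,4S)-configured, anti/anti divinyl diol of the key step.

The ligand antipode that gives the S carbinols is assigned by a test on a simple mono-ether. Both antipodes are commercial.

Step 1
Reactants: 1 trans,trans-muconic acid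
Product: 2 dimethyl (2E,4E)-hexa-2,4-dienedioate
Conditions: MeOH, H2SO4 (cat), reflux
Reagents that add atoms: methanol, CO
Why: Fischer esterification of the conjugated diacid is driven by the excess of methanol and leaves the E,E geometry untouched.

Step 2
Reactants: 2 dimethyl (2E,4E)-hexa-2,4-dienedioate
Product: 3 (2E,4E)-1,1,6,6-tetradeuteriohexa-2,4-diene-1,6-diol
Conditions: LiAlD4/AlCl3 (3:1), THF/Et2O, 0 °C; then 2, −20 → 0 °C; aq potassium sodium tartrate
Reagents that add atoms: lithium aluminium deuteride LiAlD4 (supplies the four deuterium atoms), [Li+].[2H][Al-]([2H])([2H])[2H]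
Why: Alane reduction of α,β-unsaturated esters is 1,2-selective, so both esters should become CD2OH groups while the diene stays intact.

Step 3
Reactants: 3 (2E,4E)-1,1,6,6-tetradeuteriohexa-2,4-diene-1,6-diol; 4 4-methoxybenzyl chloride (2.3 equiv)
Product: 5 (2E,4E)-1,6-bis[(4-methoxybenzyl)oxy]hexa-2,4-diene as its 1,1,6,6-D4 isotopologue
Conditions: NaH, n-Bu4NI (cat), THF/DMF, 0 °C → rt
Reagents that add atoms: none
Why: Williamson ether synthesis of a primary dialkoxide with a reactive benzylic chloride is reliable and affects neither the alkene geometry nor the label.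

Step 4
Reactants: 5 (2E,4E)-1,6-bis[(4-methoxybenzyl)oxy]hexa-2,4-diene-1,1,6,6-D4
Product: 7 (1S,2R,3R,4S)-1,4-bis(4-methoxyphenyl)-2,3-bis(2,2-dideuteriovinyl)butane-1,4-diol, via mono-rearranged lithium alkoxide 6 (not isolated)
Conditions: t-BuLi (3.0 equiv) premixed with 2,2'-(propane-2,2-diyl)bis(4-tert-butyl-4,5-dihydrooxazole) (3.3 equiv, antipode chosen for the S carbinols), pentane/Et2O, −78 °C; then H2O; ligand recovered
Reagents that add atoms: none
Why: Proposed new method: ligated t-BuLi removes a benzylic proton of 5, the α-oxybenzyllithium bonds suprafacially through a five-membered envelope transition state to the γ-carbon (diene C3) while the O–CD2 bond breaks, and the alkoxide 6 so formed still holds an (E)-allyl 4-methoxybenzyl ether that is lithiated and shifts in the same way onto diene C4, so that C2–C3 and C2''–C3'' are made and rings are not formed. The closest known reaction type is the enantioselective [2,3]-Wittig rearrangement of simple allyl benzyl ethers, methoxy-substituted ones included, with t-BuLi and a bis(oxazoline), whereas a conjugated dienyl bis-ether and two shifts in one flask have not been shown. C2 and C2'' (both S) are controlled by the chiral lithium complex, either in the choice between the enantiotopic benzylic protons or, as α-oxybenzyllithiums invert easily, by dynamic resolution of the carbanion; C3 and C3'' (both R in 7) are controlled by the E geometry, which with the aryl group exo on the envelope gives the anti pair, and the allylic centre of 6 should interfere little because an (E)-1,2-disubstituted alkene has almost no A(1,3) strain. The selectivity most needed is site selectivity of lithiation: attack at a dienylic OCH2 would give a pentadienyl anion that expels 4-methoxybenzyl oxide by 1,6-elimination, and the OCD2 groups of 5 slow this path by a large primary isotope effect without adding a step, since the label leaves with the vinyl termini in step 6. The vinylogous [2,5] shift is an eight-electron all-suprafacial process and thus symmetry-forbidden, and −78 °C disfavours the radical [1,2] and [1,4] pathways. Two ligand-controlled events in series divert mismatched events into separable diastereomers, which should raise the enantiomeric purity of twofold-symmetric 7, and a residual syn pair can be corrected after step 12, when C3 and C3'' lie next to ketones and can settle into the trans arrangement.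

Step 5
Reactants: 7 (1S,2R,3R,4S)-1,4-bis(4-methoxyphenyl)-2,3-bis(2,2-dideuteriovinyl)butane-1,4-diol
Product: 8 (1S,2R,3R,4S)-1,4-bis(tert-butyldimethylsilyloxy)-1,4-bis(4-methoxyphenyl)-2,3-bis(2,2-dideuteriovinyl)butane
Conditions: TBSOTf (3 equiv), 2,6-lutidine, CH2Cl2, 0 °C
Reagents that add atoms: tert-butyldimethylsilyl triflate, CC(C)(C)[Si](C)(C)OS(=O)(=O)C(F)(F)F
Why: Silylation with a silyl triflate and a hindered pyridine base is fast even for crowded secondary benzylic alcohols, leaves the stereocentres alone, and masks the carbinols so that no lactol or retro-aldol path opens once the aldehydes are present.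

Step 6
Reactants: 8 bis(silyl ether) of the divinyl diol
Product: 10 (2R,3R)-2,3-bis[(S)-(tert-butyldimethylsilyloxy)(4-methoxyphenyl)methyl]butanedial, via bis(ozonide) 9 (not isolated)
Conditions: O3, CH2Cl2, −78 °C, Sudan Red 7B as end-point dye; then PPh3, −78 °C → rt
Reagents that add atoms: ozone, [O-][O+]=O
Why: Ozonolysis (cycloaddition, cycloreversion and recombination to the ozonide, then reductive cleavage by the phosphine) attacks the terminal alkenes far faster than the anisyl rings when the dye marks the end point, removes the labelled CD2 termini, and keeps C3 and C3'' unchanged under neutral conditions.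

Step 7
Reactants: 11 1,3,5-trifluorobenzene
Product: 12 1,3-bis(benzyloxy)-5-fluorobenzene
Conditions: BnOH (2.1 equiv), NaH, DMF, 0 → 60 °C
Reagents that add atoms: benzyl alcohol, OCc1ccccc1
Why: In this nucleophilic aromatic substitution of fluoride by benzyl oxide every alkoxy group introduced slows the next displacement, so the reaction should stop after two exchanges.

Step 8
Reactants: 12 1,3-bis(benzyloxy)-5-fluorobenzene
Product: 13 1,5-bis(benzyloxy)-2-bromo-3-fluorobenzene
Conditions: NBS, MeCN, 0 °C
Reagents that add atoms: N-bromosuccinimide, O=C1CCC(=O)N1Br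
Why: Electrophilic aromatic bromination should go para to one benzyloxy group at the position next to the small fluorine, the site between the two benzyloxy groups being more hindered, which fixes the metalation site without relying on a regiochemically ambiguous directed lithiation.

Step 9
Reactants: 10 (2R,3R)-2,3-bis[(S)-(tert-butyldimethylsilyloxy)(4-methoxyphenyl)methyl]butanedial; 13 1,5-bis(benzyloxy)-2-bromo-3-fluorobenzene (2.6 equiv)
Product: 15 1,4-bis[2,4-bis(benzyloxy)-6-fluorophenyl]-2,3-bis[(S)-(tert-butyldimethylsilyloxy)(4-methoxyphenyl)methyl]butane-1,4-diol (C3 and C3'' arranged as in 10; C4/C4'' epimer mixture), via 2,4-bis(benzyloxy)-6-fluorophenyllithium 14 (not isolated)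
Conditions: 13, n-BuLi (2.5 equiv), THF, −78 °C; then 10, −78 → −60 °C; then H2O
Reagents that add atoms: none
Why: Bromine–lithium exchange outruns any deprotonation at −78 °C, where the ortho-fluoroaryllithium does not yet lose LiF, and 1,2-addition to both aldehydes forms C4–C4a and C4''–C4a'', the new carbinol centres needing no control because they are oxidised in step 12.

Step 10
Reactants: 15 bis(silyl ether) bis(carbinol)
Product: 16 1,4-bis[2,4-bis(benzyloxy)-6-fluorophenyl]-2,3-bis[(S)-hydroxy(4-methoxyphenyl)methyl]butane-1,4-diol (C4/C4'' epimer mixture)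
Conditions: n-Bu4NF, THF, rt
Reagents that add atoms: none
Why: Fluoride-induced silyl ether cleavage is driven by the strong Si–F bond, and since no carbonyl group is present at this stage the basic medium can cause neither retro-aldol cleavage nor elimination, while any earlier O-to-O silyl migration becomes irrelevant.

Step 11
Reactants: 16 tetraol
Product: 17 5,7,5'',7''-tetrakis(benzyloxy)-4',4'''-dimethoxy-3,3''-biflavan-4,4''-diol (2S and 2''S; both C rings 2,3-trans; C4/C4'' epimer mixture)
Conditions: KH (6 equiv), THF/DMF, 0 °C → rt, high dilution; then H2O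
Reagents that add atoms: none
Why: In this intramolecular nucleophilic aromatic substitution each benzylic C2 alkoxide attacks its own C8a–F in a six-membered closure, a ring formation known for flavans built from the same 2-fluoro-4,6-bis(benzyloxy)phenyl unit, and because only O–C8a bonds are made C2 and C2'' keep their configuration and the anti pairs become 2,3-trans rings.

Step 12
Reactants: 17 biflavan-4,4''-diol
Product: 18 (2S,3R,2''S,3''R)-5,7,5'',7''-tetrakis(benzyloxy)-4',4'''-dimethoxy-3,3''-biflavanone
Conditions: (n-Pr4N)RuO4 (10 mol%), N-methylmorpholine N-oxide, 4 Å molecular sieves, CH2Cl2, rt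
Reagents that add atoms: none
Why: The Ley–Griffith oxidation turns secondary benzylic alcohols into ketones under neutral conditions that spare the acid-labile flavan-4-ols, erases the C4 mixture, and does not endanger the diequatorial 2,3-trans arrangement, which is the favoured one next to the new ketones.

Step 13
Reactants: 18 tetrabenzyl biflavanone
Product: 19 (2S,3R,2''S,3''R)-5,7,5'',7''-tetrahydroxy-4',4'''-dimethoxy-3,3''-biflavanone
Conditions: H2 (1 atm), Pd/C, THF/MeOH, rt
Reagents that add atoms: none
Why: Catalytic hydrogenolysis removes the four O-benzyl groups much faster than it touches the cyclic C2–O bonds or the aryl ketones at atmospheric pressure in a neutral solvent, as is usual for benzylated flavanones.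

Step 14
Reactants: 19 tetrahydroxy biflavanone
Product: 20 ruixianglangdusu B
Conditions: MeOH (1.0 equiv), PPh3 (1.0 equiv), DIAD (1.0 equiv), THF, 0 °C → rt; unreacted 19 recycled
Reagents that add atoms: methanol, CO
Why: Mitsunobu etherification under neutral conditions alkylates the more acidic 7-hydroxyls while 5-OH and 5''-OH are held in hydrogen bonds to the ketones, and as the two 7-hydroxyls of 19 are homotopic either one gives 20, the mono/di distribution being statistical at one equivalent.

Compound list
1 | trans,trans-muconic acid | OC(=O)/C=C/C=C/C(=O)O | starting material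
2 | dimethyl (2E,4E)-hexa-2,4-dienedioate | COC(=O)/C=C/C=C/C(=O)OC | intermediate
3 | (2E,4E)-1,1,6,6-tetradeuteriohexa-2,4-diene-1,6-diol | [2H]C([2H])(O)/C=C/C=C/C([2H])([2H])O | intermediate
4 | 4-methoxybenzyl chloride | COc1ccc(CCl)cc1 | starting material
5 | (2E,4E)-1,6-bis[(4-methoxybenzyl)oxy]hexa-2,4-diene-1,1,6,6-D4 | COc1ccc(COC([2H])([2H])/C=C/C=C/C([2H])([2H])OCc2ccc(OC)cc2)cc1 | intermediate
6 | lithium (1S,2R,3E)-1-(4-methoxyphenyl)-5-[(4-methoxybenzyl)oxy]-2-(2,2-dideuteriovinyl)-5,5-dideuteriopent-3-en-1-olate (not isolated) | [Li+].COc1ccc(cc1)[C@@H]([O-])[C@H](C=C([2H])[2H])/C=C/C([2H])([2H])OCc1ccc(OC)cc1 | intermediate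
7 | (1S,2R,3R,4S)-1,4-bis(4-methoxyphenyl)-2,3-bis(2,2-dideuteriovinyl)butane-1,4-diol | COc1ccc(cc1)[C@@H](O)[C@H](C=C([2H])[2H])[C@@H](C=C([2H])[2H])[C@H](O)c1ccc(OC)cc1 | intermediate
8 | (1S,2R,3R,4S)-1,4-bis(tert-butyldimethylsilyloxy)-1,4-bis(4-methoxyphenyl)-2,3-bis(2,2-dideuteriovinyl)butane | COc1ccc(cc1)[C@@H](O[Si](C)(C)C(C)(C)C)[C@H](C=C([2H])[2H])[C@@H](C=C([2H])[2H])[C@H](O[Si](C)(C)C(C)(C)C)c1ccc(OC)cc1 | intermediate
9 | bis(1,2,4-trioxolane) of 8, trioxolane carbons unassigned (not isolated) | COc1ccc(cc1)[C@@H](O[Si](C)(C)C(C)(C)C)[C@H](C1OC([2H])([2H])OO1)[C@@H](C1OC([2H])([2H])OO1)[C@H](O[Si](C)(C)C(C)(C)C)c1ccc(OC)cc1 | intermediate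
10 | (2R,3R)-2,3-bis[(S)-(tert-butyldimethylsilyloxy)(4-methoxyphenyl)methyl]butanedial | COc1ccc(cc1)[C@@H](O[Si](C)(C)C(C)(C)C)[C@H](C=O)[C@@H](C=O)[C@H](O[Si](C)(C)C(C)(C)C)c1ccc(OC)cc1 | intermediate
11 | 1,3,5-trifluorobenzene | Fc1cc(F)cc(F)c1 | starting material
12 | 1,3-bis(benzyloxy)-5-fluorobenzene | Fc1cc(OCc2ccccc2)cc(OCc2ccccc2)c1 | intermediate
13 | 1,5-bis(benzyloxy)-2-bromo-3-fluorobenzene | Fc1cc(OCc2ccccc2)cc(OCc2ccccc2)c1Br | intermediate
14 | 2,4-bis(benzyloxy)-6-fluorophenyllithium (not isolated) | [Li]c1c(F)cc(OCc2ccccc2)cc1OCc1ccccc1 | intermediate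
15 | bis(silyl ether) bis(carbinol), C4/C4'' epimer mixture | COc1ccc(cc1)[C@@H](O[Si](C)(C)C(C)(C)C)[C@H](C(O)c1c(F)cc(OCc2ccccc2)cc1OCc1ccccc1)[C@@H](C(O)c1c(F)cc(OCc2ccccc2)cc1OCc1ccccc1)[C@H](O[Si](C)(C)C(C)(C)C)c1ccc(OC)cc1 | intermediate
16 | tetraol, C4/C4'' epimer mixture | COc1ccc(cc1)[C@@H](O)[C@H](C(O)c1c(F)cc(OCc2ccccc2)cc1OCc1ccccc1)[C@@H](C(O)c1c(F)cc(OCc2ccccc2)cc1OCc1ccccc1)[C@H](O)c1ccc(OC)cc1 | intermediate
17 | 5,7,5'',7''-tetrakis(benzyloxy)-4',4'''-dimethoxy-3,3''-biflavan-4,4''-diol, 2,3-trans in both units, C4/C4'' epimer mixture | COc1ccc([C@H]2Oc3cc(OCc4ccccc4)cc(OCc4ccccc4)c3C(O)[C@@H]2[C@H]2C(O)c3c(OCc4ccccc4)cc(OCc4ccccc4)cc3O[C@@H]2c2ccc(OC)cc2)cc1 | intermediate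
18 | (2S,3R,2''S,3''R)-5,7,5'',7''-tetrakis(benzyloxy)-4',4'''-dimethoxy-3,3''-biflavanone | COc1ccc([C@H]2Oc3cc(OCc4ccccc4)cc(OCc4ccccc4)c3C(=O)[C@@H]2[C@H]2C(=O)c3c(OCc4ccccc4)cc(OCc4ccccc4)cc3O[C@@H]2c2ccc(OC)cc2)cc1 | intermediate
19 | (2S,3R,2''S,3''R)-5,7,5'',7''-tetrahydroxy-4',4'''-dimethoxy-3,3''-biflavanone | COc1ccc([C@H]2Oc3cc(O)cc(O)c3C(=O)[C@@H]2[C@H]2C(=O)c3c(O)cc(O)cc3O[C@@H]2c2ccc(OC)cc2)cc1 | intermediate
20 | ruixianglangdusu B, (2S,3R,2''S,3''R)-5,7,5''-trihydroxy-7'',4',4'''-trimethoxy-3,3''-biflavanone | COc1ccc([C@H]2Oc3cc(O)cc(O)c3C(=O)[C@@H]2[C@H]2C(=O)c3c(O)cc(OC)cc3O[C@@H]2c2ccc(OC)cc2)cc1 | target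

Total step count: 14. Longest linear sequence: 12 (steps 1–6 and 9–14).

Steps most likely to fail

1. Step 4.
- What may go wrong:
  - Lithiation may still occur at a dienylic carbon and end in 1,6-elimination.
  - t-BuLi may add to the diene.
  - The carbanion may dissociate into a radical pair stabilised by the pentadienyl unit and recombine in a [1,2] or [1,4] sense.
  - The second lithiation may stall in mixed aggregates with the first alkoxide.
  - Facial control in the second shift may be poor.
- Fallback: it uses known reaction types, sets out from 3 and returns at 7. Acetylation of 3 (Ac2O, pyridine) gives (2E,4E)-1,1,6,6-tetradeuteriohexa-2,4-diene-1,6-diyl diacetate F1. Allylic borylation with B2pin2 under Ni(cod)2/PCy3 catalysis gives the linear (2E,4E)-hexa-2,4-diene-1,6-diyl bis(pinacol boronate)-D4 F2. F2 is then combined with commercial 4-methoxybenzaldehyde (2.2 equiv) and the chiral phosphoric acid 3,3'-bis(2,4,6-triisopropylphenyl)-BINOL hydrogen phosphate in toluene at −30 °C. The first allylboration runs through a chair transition state at C3, shifts the double bond, and leaves a new (E)-allylboronate that adds at C4. The E geometry gives the anti pairs, the acid enantiomer is chosen for the S carbinols, and the same two bonds are formed.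

2. Step 9.
- What may go wrong:
  - After the first addition the γ-oxido aldehyde may close to a lactolate. This would withhold the second aldehyde at the low temperature that the ortho-fluoroaryllithium requires.
  - The basic reagent may enolise the hindered aldehyde and trigger loss of silanolate.
- Fallback: it sets out from 12 and 10 and returns at 15. Iodination of 12 (N-iodosuccinimide, CF3CO2H cat, MeCN) gives 1,5-bis(benzyloxy)-3-fluoro-2-iodobenzene F3. F3 is joined to both aldehydes of 10 by Nozaki–Hiyama–Kishi coupling (CrCl2 in excess, NiCl2 cat, DMF, rt). The arylchromium species is non-basic and thermally robust, so the reaction can be run at room temperature until both carbonyl groups are consumed.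

3. Step 11.
- What may go wrong:
  - Fluoride displacement on a ring without an acceptor group may be too slow.
  - At the temperature then needed, a seven-membered closure by a C4 alkoxide or decomposition may compete.
- Fallback: it sets out from 15 and returns at 18. The carbinols are oxidised first ((n-Pr4N)RuO4, N-methylmorpholine N-oxide) to the bis(silyloxy) bis(aryl ketone) F4. Et3N·3HF in MeCN then frees the bis(β-hydroxy ketone) F5 without forming an alkoxide. K2CO3 in DMF at rt closes both rings by carbonyl-activated fluoride displacement. The mild base is chosen to hold back retro-aldol cleavage and dehydration.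

Further compounds
F1 | step 4 | (2E,4E)-1,1,6,6-tetradeuteriohexa-2,4-diene-1,6-diyl diacetate | CC(=O)OC([2H])([2H])/C=C/C=C/C([2H])([2H])OC(C)=O
F2 | step 4 | (2E,4E)-1,6-bis(4,4,5,5-tetramethyl-1,3,2-dioxaborolan-2-yl)hexa-2,4-diene-1,1,6,6-D4 | [2H]C([2H])(B1OC(C)(C)C(C)(C)O1)/C=C/C=C/C([2H])([2H])B1OC(C)(C)C(C)(C)O1
F3 | step 9 | 1,5-bis(benzyloxy)-3-fluoro-2-iodobenzene | Fc1cc(OCc2ccccc2)cc(OCc2ccccc2)c1I
F4 | step 11 | (2R,3R)-1,4-bis[2,4-bis(benzyloxy)-6-fluorophenyl]-2,3-bis[(S)-(tert-butyldimethylsilyloxy)(4-methoxyphenyl)methyl]butane-1,4-dione | COc1ccc(cc1)[C@@H](O[Si](C)(C)C(C)(C)C)[C@H](C(=O)c1c(F)cc(OCc2ccccc2)cc1OCc1ccccc1)[C@@H](C(=O)c1c(F)cc(OCc2ccccc2)cc1OCc1ccccc1)[C@H](O[Si](C)(C)C(C)(C)C)c1ccc(OC)cc1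
F5 | step 11 | (2R,3R)-1,4-bis[2,4-bis(benzyloxy)-6-fluorophenyl]-2,3-bis[(S)-hydroxy(4-methoxyphenyl)methyl]butane-1,4-dione | COc1ccc(cc1)[C@@H](O)[C@H](C(=O)c1c(F)cc(OCc2ccccc2)cc1OCc1ccccc1)[C@@H](C(=O)c1c(F)cc(OCc2ccccc2)cc1OCc1ccccc1)[C@H](O)c1ccc(OC)cc1
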